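The C2=C3 alkene next to the C4 methoxy carbon of the cyclohexenone ring is read as lost methanol, and quaternary C6 as an inserted carbon. Taking both away leaves (3R,4R)-3,4-dimethoxycyclopentanone, whose twofold axis makes both α-methylenes and both carbonyl faces homotopic. The key step inserts the diazo carbon of a side-chain diazoalkane (future C6, with C7 and C8 already set) between C1 and either α-CH2. This enlarges the five-membered ring to the six-membered one with no regiochemical question. DBU in the same flask expels the C3 methoxy group and unveils the C1-C3 enone with C4 intact. Allylation of the cross-conjugated dienolate then sets C6.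

Key step: step 9

Remark: route labels are ring C1 (C=O), C2=C3, C4 (OMe), C5 (CH2), C6 (quaternary) and side chain C8 (CHMe on C6), C7 (ArCH-O); (R)-TRIP is assumed to deliver the crotyl group to the re face of 1, as it does with other aromatic aldehydes.

Step 1
Reactants: 1 3,4,5-trimethoxybenzaldehyde; 2 (Z)-crotylboronic acid pinacol ester
Product: 3 (1R,2S)-2-methyl-1-(3,4,5-trimethoxyphenyl)but-3-en-1-ol
Conditions: (R)-TRIP [(R)-3,3'-bis(2,4,6-triisopropylphenyl)-BINOL hydrogen phosphate, 5 mol %], 4 Å MS, toluene, -30 °C; aq. NaHCO3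
Reagents that add atoms: none
Why: Chiral-phosphoric-acid-catalysed crotylboration runs through a closed chair transition state, so the Z-boronate gives the syn C7/C8 relationship and the catalyst directs re-face attack on the aldehyde, setting 7R and 8S.

Step 2
Reactants: 3 homoallylic alcohol
Product: 4 tert-butyl{[(1R,2S)-2-methyl-1-(3,4,5-trimethoxyphenyl)but-3-en-1-yl]oxy}dimethylsilane
Conditions: TBSOTf, 2,6-lutidine, CH2Cl2, 0 °C
Reagents that add atoms: tert-butyldimethylsilyl trifluoromethanesulfonate CC(C)(C)[Si](C)(C)OS(=O)(=O)C(F)(F)F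
Why: Silyl triflate silylation protects the hindered benzylic alcohol without touching a stereocentre, and the bulky OTBS group later shields one face of the dienolate.

Step 3
Reactants: 4 TBS ether
Product: 5 (2R,3R)-3-(tert-butyldimethylsilyloxy)-2-methyl-3-(3,4,5-trimethoxyphenyl)propanal
Conditions: O3, CH2Cl2, -78 °C (stopped at alkene consumption); PPh3, -78 °C to rt
Reagents that add atoms: ozone [O-][O+]=O
Why: Ozonolysis with reductive work-up cleaves the only alkene far faster than ozone attacks the arene, and the neutral conditions preserve the α-stereocentre C8 (its descriptor changes only through CIP priorities).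

Step 4
Reactants: 5 aldehyde
Product: 6 (E)-[(2S,3R)-3-(tert-butyldimethylsilyloxy)-2-methyl-3-(3,4,5-trimethoxyphenyl)propylidene]hydrazine
Conditions: N2H4·H2O (10 equiv), EtOH, 0 °C to rt
Reagents that add atoms: hydrazine NN
Why: Hydrazone condensation with a large excess of hydrazine outruns azine formation and β-elimination of the silyloxy group, and it leaves C7 and C8 unchanged.

Step 5
Reactants: 7 dimethyl D-tartrate, (2S,3S)
Product: 8 dimethyl (2S,3S)-2,3-dimethoxybutanedioate
Conditions: MeI, Ag2O, CH2Cl2, rt, dark
Reagents that add atoms: iodomethane CI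
Why: Purdie methylation etherifies both secondary alcohols under nearly neutral conditions, so the α-stereocentres of the diester are not epimerised.

Step 6
Reactants: 8 dimethoxy diester
Product: 9 (2R,3R)-2,3-dimethoxybutane-1,4-diol
Conditions: LiAlH4, THF, 0 °C to reflux; aqueous NaOH work-up
Reagents that add atoms: none
Why: Hydride reduction of both esters gives the 1,4-diol with the ether stereocentres untouched (the descriptors change only through CIP priorities).

Step 7
Reactants: 9 diol
Product: 10 (2R,3R)-2,3-dimethoxybutane-1,4-diyl bis(4-methylbenzenesulfonate)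
Conditions: TsCl (2.3 equiv), pyridine, 0 °C
Reagents that add atoms: 4-methylbenzenesulfonyl chloride Cc1ccc(cc1)S(=O)(=O)Cl
Why: Cold bis-sulfonylation activates both primary alcohols quickly enough to avoid closure to the tetrahydrofuran.

Step 8
Reactants: 10 ditosylate; 11 tosylmethyl isocyanide (TosMIC)
Product: 13 (3R,4R)-3,4-dimethoxycyclopentanone, via cyclic isocyanide sulfone 12 (not isolated)
Conditions: NaH (2.2 equiv), NaI (10 mol %), DMSO/Et2O, 0 °C to rt; then conc. HCl, Et2O/CH2Cl2, 0 °C, short contact
Reagents that add atoms: water O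
Why: In the van Leusen ketone synthesis TosMIC acts as a carbonyl dianion equivalent, undergoing two SN2 alkylations (the second a 5-exo-tet closure) at carbons that carry no stereocentre, and brief acid hydrolysis then frees the ketone C1.

Step 9
Reactants: 6 hydrazone; 13 (3R,4R)-3,4-dimethoxycyclopentanone
Product: 16 (4R)-4-methoxy-6-[(1R,2S)-1-(tert-butyldimethylsilyloxy)-1-(3,4,5-trimethoxyphenyl)propan-2-yl]cyclohex-2-en-1-one (C6 epimers), via diazoalkane 14 (not isolated), via dimethoxycyclohexanone 15 (not isolated)
Conditions: (COCl)2, DMSO, THF, -78 °C, then 6, Et3N, -78 °C (cold filtration gives a solution of 14); 13, Sc(OTf)3 (10 mol %), CH2Cl2/toluene, -78 to -20 °C; then DBU, 0 to 40 °C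
Reagents that add atoms: none
Why: Activated-DMSO dehydrogenation of hydrazone 6 gives the non-stabilised diazoalkane 14, whose nucleophilic carbon (future C6) adds to the Sc(OTf)3-bound carbonyl C1 of 13, and in the diazonium betaine an α-CH2 antiperiplanar to N2 shifts from C1 to C6 as nitrogen leaves, so the five-membered ring C1-C2-C3-C4-C5 becomes the six-membered ring of 15. This is the Lewis-acid-catalysed Büchner-Curtius-Schlotterbeck (Tiffeneau-Demjanov type) homologation of cycloalkanones with substituted diazomethanes, a known reaction type, and the ring forms by enlargement through a 1,2-carbon shift rather than by end-to-end cyclisation. The selectivity the step would need, namely which α-carbon migrates, is removed by design, because the twofold axis of 13 makes both carbonyl faces and both α-methylenes homotopic and either shift gives the same constitution with the 3R,4R methoxy carbons untouched as spectators. C6 arises as an inconsequential epimer mixture (it is planarised in step 10), C7 and C8 pass through unchanged, and C4 keeps the tartrate configuration. Over-homologation is held back because 15 is α-branched and more hindered than 13. DBU then removes an acidic C2 proton and expels the C3 methoxy group (E1cB), the only β-leaving group available since C5 bears none, which installs C2=C3 and leaves the C4 ether as the γ-substituent of enone 16.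

Step 10
Reactants: 16 enone
Product: 18 (4R,6R)-6-allyl-4-methoxy-6-[(1R,2S)-1-(tert-butyldimethylsilyloxy)-1-(3,4,5-trimethoxyphenyl)propan-2-yl]cyclohex-2-en-1-one (O-TBS-megaphone), via lithium dienolate 17 (not isolated)
Conditions: LiN(i-Pr)2 (1.1 equiv), THF, -78 °C; DMPU, allyl bromide, -78 to -20 °C
Reagents that add atoms: allyl bromide C=CCBr
Why: Kinetic α'-deprotonation removes the only sp3 α-proton so both C6 epimers converge on planar 17, and enolate alkylation occurs anti to the CH(OTBS)Ar group in the A1,3-minimised rotamer (C8-H eclipsing C1-O) and trans to the C4 methoxy group, two matched effects that set 6R.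

Step 11
Reactants: 18 O-TBS-megaphone
Product: 20 megaphone acetate, via megaphone 19 (not isolated)
Conditions: TBAF, AcOH, THF, 0 °C to rt; then Et3N, Ac2O, DMAP, rt
Reagents that add atoms: acetic anhydride CC(=O)OC(C)=O
Why: Buffered fluoride desilylation spares the γ-methoxy enone, and DMAP-catalysed acetylation of the freed C7 alcohol proceeds with retention because the C7-O bond is never broken.

Compound list
1 | 3,4,5-trimethoxybenzaldehyde | COc1cc(C=O)cc(OC)c1OC | starting material
2 | (Z)-crotylboronic acid pinacol ester | C/C=C\CB1OC(C)(C)C(C)(C)O1 | starting material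
3 | (1R,2S)-2-methyl-1-(3,4,5-trimethoxyphenyl)but-3-en-1-ol | C=C[C@H](C)[C@@H](O)c1cc(OC)c(OC)c(OC)c1 | intermediate
4 | TBS ether of 3 | C=C[C@H](C)[C@@H](O[Si](C)(C)C(C)(C)C)c1cc(OC)c(OC)c(OC)c1 | intermediate
5 | (2R,3R)-3-(tert-butyldimethylsilyloxy)-2-methyl-3-(3,4,5-trimethoxyphenyl)propanal | O=C[C@H](C)[C@@H](O[Si](C)(C)C(C)(C)C)c1cc(OC)c(OC)c(OC)c1 | intermediate
6 | (E)-hydrazone of 5, (2S,3R) | N/N=C/[C@H](C)[C@@H](O[Si](C)(C)C(C)(C)C)c1cc(OC)c(OC)c(OC)c1 | intermediate
7 | dimethyl D-tartrate, (2S,3S) | COC(=O)[C@@H](O)[C@H](O)C(=O)OC | starting material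
8 | dimethyl (2S,3S)-2,3-dimethoxybutanedioate | COC(=O)[C@@H](OC)[C@H](OC)C(=O)OC | intermediate
9 | (2R,3R)-2,3-dimethoxybutane-1,4-diol | OC[C@@H](OC)[C@H](OC)CO | intermediate
10 | (2R,3R)-2,3-dimethoxybutane-1,4-diyl bis(4-methylbenzenesulfonate) | Cc1ccc(cc1)S(=O)(=O)OC[C@@H](OC)[C@H](OC)COS(=O)(=O)c1ccc(C)cc1 | intermediate
11 | tosylmethyl isocyanide | [C-]#[N+]CS(=O)(=O)c1ccc(C)cc1 | starting material
12 | (3R,4R)-1-isocyano-3,4-dimethoxy-1-(4-methylphenylsulfonyl)cyclopentane (C1 not stereogenic) | [C-]#[N+]C1(C[C@@H](OC)[C@H](OC)C1)S(=O)(=O)c1ccc(C)cc1 | intermediate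
13 | (3R,4R)-3,4-dimethoxycyclopentanone | O=C1C[C@@H](OC)[C@H](OC)C1 | intermediate
14 | tert-butyl{[(1R,2S)-3-diazo-2-methyl-1-(3,4,5-trimethoxyphenyl)propyl]oxy}dimethylsilane | [N-]=[N+]=C[C@H](C)[C@@H](O[Si](C)(C)C(C)(C)C)c1cc(OC)c(OC)c(OC)c1 | intermediate
15 | (3R,4R)-3,4-dimethoxy-6-[(1R,2S)-1-(tert-butyldimethylsilyloxy)-1-(3,4,5-trimethoxyphenyl)propan-2-yl]cyclohexanone (route numbering, C6 epimers) | C1([C@H](C)[C@@H](O[Si](C)(C)C(C)(C)C)c2cc(OC)c(OC)c(OC)c2)C[C@@H](OC)[C@H](OC)CC1=O | intermediate
16 | (4R)-4-methoxy-6-[(1R,2S)-1-(tert-butyldimethylsilyloxy)-1-(3,4,5-trimethoxyphenyl)propan-2-yl]cyclohex-2-en-1-one (C6 epimers) | C1([C@H](C)[C@@H](O[Si](C)(C)C(C)(C)C)c2cc(OC)c(OC)c(OC)c2)C[C@@H](OC)C=CC1=O | intermediate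
17 | cross-conjugated lithium dienolate of 16 | [Li]OC1=C([C@H](C)[C@@H](O[Si](C)(C)C(C)(C)C)c2cc(OC)c(OC)c(OC)c2)C[C@@H](OC)C=C1 | intermediate
18 | O-TBS-megaphone, (4R,6R,7R,8S) | C=CC[C@]1([C@H](C)[C@@H](O[Si](C)(C)C(C)(C)C)c2cc(OC)c(OC)c(OC)c2)C[C@@H](OC)C=CC1=O | intermediate
19 | megaphone | C=CC[C@]1([C@H](C)[C@@H](O)c2cc(OC)c(OC)c(OC)c2)C[C@@H](OC)C=CC1=O | intermediate
20 | megaphone acetate, (4R,6R)-6-allyl-4-methoxy-6-[(1R,2S)-1-acetoxy-1-(3,4,5-trimethoxyphenyl)propan-2-yl]cyclohex-2-en-1-one | C=CC[C@]1([C@H](C)[C@@H](OC(C)=O)c2cc(OC)c(OC)c(OC)c2)C[C@@H](OC)C=CC1=O | target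

Total step count: 11. Longest linear sequence: 7 steps (1-4, 9-11); the ketone branch 5-8, 9-11 is equally long.

Steps most likely to fail

Step 9. The hindered secondary-alkyl diazoalkane may lose nitrogen by 1,2-hydride shift or couple to the azine before it meets the ketone. Residual amine or sulfide may deactivate the Lewis acid. The betaine may also collapse to a spiro-epoxide instead of migrating. The fallback sets out from 6 and 13 and comes back at 15, and it replaces the diazo and Lewis-acid chemistry with an anionic β-oxido carbenoid ring enlargement. Hydrazone 6 is converted with CuBr2 and LiOt-Bu into the gem-dibromide F1. F1 is deprotonated with LiN(i-Pr)2 at -95 °C and added to 13 to give the dibromocarbinol F2. Two equivalents of n-BuLi then form the alkoxide and exchange one bromine, and the carbenoid rearranges by the same symmetry-protected 1,2-shift to the ring-enlarged lithium enolate. Protonation gives 15, and DBU treatment as in step 9 continues to 16.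

Step 10. C-alkylation at the hindered, fully substituted dienolate carbon may be slow. That would allow O-allylation, proton exchange leading to loss of methanol and aromatisation, or erosion of facial selectivity. The fallback sets out from 16 and comes back at 18, and it moves the quaternary centre to catalyst control. Treating 16 with KN(SiMe3)2 and allyl chloroformate gives the allyl dienol carbonate F3. Tsuji decarboxylative allylation of F3 with Pd2(dba)3 and (S)-t-Bu-PHOX in toluene delivers the allyl group to the same face that the substrate prefers.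

Step 8. E2 loss of sulfonate next to the methoxy groups and intermolecular alkylation to oligomers may compete with ring closure, and the acid hydrolysis may trigger loss of methanol from the β-methoxy ketone. The fallback sets out from 10 and comes back at 13, and it uses a Corey-Seebach acyl-anion equivalent instead. 1,3-Dithiane is lithiated with n-BuLi and alkylated with 10, then lithiated again to close the spiro-dithiane F4. F4 is unmasked under nearly neutral conditions with MeI and CaCO3 in aqueous MeCN.

Further compounds
F1 | step 9 | tert-butyl{[(1R,2R)-3,3-dibromo-2-methyl-1-(3,4,5-trimethoxyphenyl)propyl]oxy}dimethylsilane | BrC(Br)[C@H](C)[C@@H](O[Si](C)(C)C(C)(C)C)c1cc(OC)c(OC)c(OC)c1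
F2 | step 9 | (3R,4R)-1-[(2R,3R)-1,1-dibromo-3-(tert-butyldimethylsilyloxy)-2-methyl-3-(3,4,5-trimethoxyphenyl)propyl]-3,4-dimethoxycyclopentan-1-ol | OC1(C[C@@H](OC)[C@H](OC)C1)C(Br)(Br)[C@H](C)[C@@H](O[Si](C)(C)C(C)(C)C)c1cc(OC)c(OC)c(OC)c1
F3 | step 10 | allyl (4R)-4-methoxy-6-[(1R,2S)-1-(tert-butyldimethylsilyloxy)-1-(3,4,5-trimethoxyphenyl)propan-2-yl]cyclohexa-1(6),2-dien-1-yl carbonate | C=CCOC(=O)OC1=C([C@H](C)[C@@H](O[Si](C)(C)C(C)(C)C)c2cc(OC)c(OC)c(OC)c2)C[C@@H](OC)C=C1
F4 | step 8 | (2R,3R)-2,3-dimethoxy-6,10-dithiaspiro[4.5]decane | S1CCCSC12C[C@@H](OC)[C@H](OC)C2
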